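Numbering used throughout: the pyran is O1, C2 to C6; the side chain on C6 is C7–C8; ring A is the aryl group on C2 and ring B the aryl group on C8. Compounds 1 to 16 are defined in the steps and listed after them.

## Analysis of the target

Compound 16 is a cyclised diarylheptanoid: a tetrahydropyran that carries a 4-hydroxy-3-methoxyphenyl group (ring A) on C2, a hydroxyl on C4 and, on C6, a two-carbon chain C7–C8 ending in a second 4-hydroxy-3-methoxyphenyl group (ring B). The stereocentres are C2 (S), C4 (R) and C6 (S), and all three substituents lie on the same face of the ring, so in the chair all are equatorial. This is the thermodynamically preferred arrangement, so C6 and C4 can be set from C2 by substrate control and only one centre needs an external chiral agent. The sensitive groups are the two guaiacol-type phenols, which oxidise readily, and the C2–O1 bond, a benzylic ether para to an oxygen donor. That bond can ionise under acid (ring opening, loss of configuration at C2) and can be cut by hydrogenolysis. The difficulty is that the two aryl groups are identical in 16 but must behave differently on the way: the carbon next to ring A must never become a cation, whereas a helper oxygen on the carbon next to ring B must be removable. The route rests on the C6 side chain: C8 is a benzylic methylene that can stem from the carbonyl carbon of a vanillin-type aldehyde, C6–C7 can stem from a vinyl group on O1, and the C4 carbinol can be masked as an exocyclic methylene left behind by an allylsilane. With these assignments ring and chain can be assembled in one cationic cascade from two halves that both derive from vanillin (1).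

## Retrosynthetic reasoning

Target 16 is traced back to 15 and then to 14 by placing a benzyl ether on the ring-B phenol and a pivalate on the ring-A phenol. No skeletal bond is cut. The two groups differ on purpose: the acyl group makes ring A a poor donor, so the C2–O1 bond resists ionisation in every acidic step, while the alkyl ether leaves ring B a strong donor. Forward, an ester methanolysis is followed by a hydrogenolysis, so that the last operation on the polar bisphenol is a neutral one.

In 14 the C8–H bond is exchanged for a C8–O bond, which leads to diol 13. This hydroxyl sits on a benzylic carbon para to the benzyloxy group of ring B, so it can be removed by ionisation and hydride capture without touching the C4 hydroxyl or the deactivated C2–O1 bond. The gain is that C8 becomes a carbonyl-derived carbon, which makes an aryl aldehyde the ring-B building block. The configuration at C8 does not matter.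

The C4 carbinol of 13 is taken back to ketone 12, and the ketone to the exocyclic alkene of 11. Forward, oxidative cleavage of the 1,1-disubstituted alkene is followed by hydride addition. On a 2,6-cis tetrahydropyran-4-one a small hydride attacks along the axial direction and gives the equatorial, all-cis alcohol, so C4 is set by the ring. The alkene is cleaved before the deoxygenation because the acid used there would protonate it.

Alkene 11 is the point of the main disconnection: the C7–C8 and C5–C6 bonds are cut together, which gives vinyl ether 7 and aldehyde 8. These are the two bonds that form when an enol ether adds to an activated aldehyde and the resulting oxocarbenium ion 9 is caught by an allylsilane. C7 is the nucleophilic enol ether carbon, C6 the cationic carbon and C5 the allylsilane terminus, and the silicon-bearing carbon ends as the methylene on C4. Cutting O1–C6 and C5–C6 instead (alcohol 5 plus a three-carbon aryl aldehyde) would also close the ring, but that aldehyde would have to be made separately. The chosen cut lets both halves start from aldehydes of the vanillin (1) type and forms the ring, the chain bond and the C6 stereocentre in one flask. Forward, the step has to place C6 cis to C2 and keep the configuration at C2.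

Vinyl ether 7 is cut at the O1–C6 bond into alcohol 5 and ethyl vinyl ether (6). The forward reaction is a vinyl transfer that must be neither acidic (the allylsilane and the acetal-forming vinyl ether would react) nor strongly basic (the pivalate).

Alcohol 5 is cut at the C2–C3 bond into aldehyde 2 and allylstannane 4. The reagent carries a stannane and a silane on the same 2-methylenepropane-1,3-diyl unit. The stannane end is the more reactive and adds to the aldehyde under a chiral Lewis acid catalyst, which sets C2, the only stereocentre set by an external chiral agent. The silane end is kept for the cascade.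

Aldehyde 2 is the pivalate of vanillin (1), and stannane 4 comes from allyl chloride 3 by displacement with a stannyl anion. Aldehyde 8, the benzyl ether of 1, is bought.

## Alternatives that were turned down

Alternative 1: C4 is made a linchpin and the C3–C4 and C4–C5 bonds are cut; no bond to the ring oxygen is formed.
- Forward key step: lithiated silyl dithiane A1 opens alkyl epoxide A2 at its terminal carbon (C4–C5). A polar cosolvent then triggers a 1,4-shift of silicon from carbon to the new alkoxide, and the regenerated dithiane anion opens aryl epoxide A3 (C3–C4) to give open-chain dithiane A4.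
- In its favour: three pieces are joined in one flask, C2 and C6 are each set by a reagent-controlled epoxide, C4 arrives at the ketone oxidation level, and C8 is already a methylene, so no helper oxygen has to be removed.
- Against it: the pyran ring is still open in A4, and closing it means displacing one carbinol by the other. The easy closure, ionisation at the electron-rich benzylic C2, discards the very stereocentre that A3 was made enantiopure to deliver; an SN2 closure needs extra activation and protecting-group steps.
- Further drawbacks: A3 is an electron-rich styrene oxide that is hard to obtain and keep as one enantiomer and may open at the benzylic carbon or rearrange. The dithiane must later be removed by thiophilic or oxidative means next to two electron-rich rings.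
- Comparison: with the two epoxides, the coupling, dethioketalisation, ring closure, reduction and deprotection, the route should be several steps longer than the ten planned here. It is stronger in that C2 and C6 are fixed independently, so any diastereomer could be reached. The chosen cascade offers instead a ring that closes in the same step that joins the halves, and a C6 centre that needs no reagent of its own.

Alternative 2: the O1–C2 and C3–C4 bonds are cut, dividing the ring into a 1-oxadiene (O1=C6–C5=C4) and a two-carbon dienophile (C2=C3).
- Forward key step: Lewis-acid-activated β-benzoyloxy enone A5 would add to electron-rich styrene A6 in an inverse-demand oxa-Diels–Alder reaction to give dihydropyran A7, with C2 and C4 cis through an endo transition state. Hydrogenation of the C5=C6 enol ether from the face away from both substituents would then set C6.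
- In its favour: both partners are two or three steps from cheap aryl feedstocks, the C4 oxygen and the saturated C7–C8 chain are present from the start, and the ring, two bonds and two stereocentres arise at once. As a racemic route it would be clearly shorter than the chosen one.
- Against it for the single enantiomer: neither partner carries a stereocentre. The chiral Lewis acids established for this cycloaddition need a heterodiene with two-point binding and an enol ether dienophile, not a monodentate acyloxy enone and a styrene, so the absolute configuration has no defensible source.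
- Further drawbacks: A6 is prone to cationic oligomerisation under the Lewis acid, A5 can lose benzoate, and A7 is both an allylic benzoate and a 2-aryl enol ether and so ionises easily.
- Comparison: the chosen strategy is longer, but it takes its absolute configuration from a catalytic allylation of wide scope and relays it to C6 and C4 through chair transition states.

Alternative 3: only the C2–C3 bond is cut; O1–C2 is already present as a benzylic ether and C3–C4 as an enol acetate.
- Forward key step: a quinone oxidant would abstract hydride from the benzylic methylene of ether A8 (activated by ring A). The enol acetate carbon would attack the aryl-stabilised oxocarbenium ion through a chair to give the 2,6-cis tetrahydropyranone A9.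
- In its favour: the electron-rich ring A helps here, whereas in the chosen route it has to be tamed. The C6 stereocentre is a non-benzylic carbinol that cannot racemise. A9 already has the C4 ketone and the saturated chain, so the endgame is one hydride reduction and one hydrogenolysis of two identical benzyl ethers. On endgame economy this plan is stronger than the chosen one.
- Against it: ring B is as electron-rich as ring A, so the C8 methylene and the two O-benzyl methylenes compete for the oxidant, and A9 retains a doubly activated C2–H. Selectivity would rest on rate differences between similar sites, not on a structural difference.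
- Step economy: A8 is built linearly (chiral homopropargylic alcohol, etherification with a labile electron-rich benzyl electrophile, addition of a carboxylic acid across the alkyne), so the overall count should be close to that of the chosen route.
- Comparison: the chosen strategy offers a convergent union of two vanillin-derived halves, no oxidant in the presence of the electron-rich rings, and chemoselectivity built into the molecule by the pivalate/benzyl difference.

Key step: step 5

Remark on the chemistry: (S)-BINOL with Ti(OiPr)4 is taken to direct the allyl group to the Si face of an aryl aldehyde and so to give the (S)-carbinol; should the check at step 3 show the opposite sense, (R)-BINOL is used and nothing else changes. Compounds 3, 6 and 8 are taken as purchased.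

## Route

Step 1
Reactants: 1 vanillin (4-hydroxy-3-methoxybenzaldehyde)
Product: 2 4-formyl-2-methoxyphenyl 2,2-dimethylpropanoate
Conditions: PivCl, Et3N, DMAP (cat.), CH2Cl2, 0 °C to rt
Reagents that add atoms: pivaloyl chloride, CC(C)(C)C(=O)Cl
Why: Acylation of a phenol by an acid chloride under nucleophilic catalysis; the hindered aryl ester should survive the Lewis acids, the periodate and the cold borohydride used later, and it turns ring A into a weak donor.

Step 2
Reactants: 3 3-chloro-2-(trimethylsilylmethyl)prop-1-ene
Product: 4 tributyl[2-(trimethylsilylmethyl)prop-2-en-1-yl]stannane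
Conditions: Bu3SnH, LiN(iPr)2, THF, 0 °C; then 3, −78 °C to rt
Reagents that add atoms: tributyltin hydride, CCCC[SnH](CCCC)CCCC
Why: Nucleophilic substitution of an allylic chloride by Bu3SnLi made in the flask; direct and allylic (SN2') attack lead to the same product, so regiochemistry is not an issue.

Step 3
Reactants: 2 4-formyl-2-methoxyphenyl 2,2-dimethylpropanoate; 4 tributyl[2-(trimethylsilylmethyl)prop-2-en-1-yl]stannane
Product: 5 4-[(1S)-1-hydroxy-3-(trimethylsilylmethyl)but-3-en-1-yl]-2-methoxyphenyl 2,2-dimethylpropanoate
Conditions: (S)-BINOL (20 mol%), Ti(OiPr)4 (10 mol%), 4 Å MS, CH2Cl2, −20 °C; aq. NaHCO3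
Reagents that add atoms: none
Why: Keck asymmetric allylation: the chiral titanium binaphtholate activates the aldehyde and the stannane terminus adds through an open SE2' transition state, while the less nucleophilic allylsilane stays intact. Attack on the Si face should give the (S)-carbinol (future C2); the enantiomeric purity should be checked here by chiral HPLC.

Step 4
Reactants: 5 4-[(1S)-1-hydroxy-3-(trimethylsilylmethyl)but-3-en-1-yl]-2-methoxyphenyl 2,2-dimethylpropanoate; 6 ethyl vinyl ether
Product: 7 4-[(1S)-1-(ethenyloxy)-3-(trimethylsilylmethyl)but-3-en-1-yl]-2-methoxyphenyl 2,2-dimethylpropanoate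
Conditions: Pd(OCOCF3)2 (2 mol%), 4,7-diphenyl-1,10-phenanthroline (2 mol%), Et3N (10 mol%), 6 as solvent, rt
Reagents that add atoms: none
Why: Transfer vinylation: alkoxypalladation of the vinyl ether by the alcohol and β-alkoxide elimination exchange the ethoxy group for the alkoxide of 5, and the large excess of 6 drives the equilibrium. The amine keeps the medium free of acid, so no mixed acetal should form and the allylsilane should not be protonated; the stereocentre is not involved.

Step 5
Reactants: 7 4-[(1S)-1-(ethenyloxy)-3-(trimethylsilylmethyl)but-3-en-1-yl]-2-methoxyphenyl 2,2-dimethylpropanoate; 8 4-benzyloxy-3-methoxybenzaldehyde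
Product: 11 4-[(2S,6R)-6-[2-(4-benzyloxy-3-methoxyphenyl)-2-hydroxyethyl]-4-methylidenetetrahydro-2H-pyran-2-yl]-2-methoxyphenyl 2,2-dimethylpropanoate (2,6-cis; both C8 epimers), via oxocarbenium ion 9 (not isolated), via difluoroboryl ether 10 (not isolated)
Conditions: BF3·OEt2 (2.5 equiv), 2,6-di-tert-butyl-4-methylpyridine (2 equiv), 8 (1.5 equiv), CH2Cl2, −78 °C; aq. NaHCO3
Reagents that add atoms: none
Why: BF3·OEt2 activates aldehyde 8, and the unsubstituted vinyl carbon of 7 (the future C7) adds to it in a Mukaiyama-type aldol step, which forms C7–C8 and leaves oxocarbenium ion 9 with the charge on C6. The tethered 2-(silylmethyl)allyl group then attacks C6 with its terminal methylene carbon (the future C5) in a silyl-Prins closure, the tetrahydropyran ring closing 6-endo with respect to both the C6=O1 bond and the alkene, and the β-silyl cation at C4 loses silicon to fluoride to leave the exocyclic methylene and boryl ether 10, which the work-up hydrolyses to 11. The closest known reaction type is the Mukaiyama aldol–Prins cascade of vinyl ethers of 2-(silylmethyl)allyl carbinols with aldehydes under BF3·OEt2 and a hindered pyridine, here used on a benzylic ether. C6 is set by a chair transition state in which the ring-A aryl group on C2 and the C7 chain of the (E)-oxocarbenium ion are both equatorial, so the ring should form 2,6-cis (2S,6R in 11, the R arising only from the priority of the C8 oxygen); C8 forms without control and becomes a methylene in step 8. The step needs ring closure to outrun benzylic ionisation of C2–O1, 2-oxonia-Cope scrambling of C2 and addition of a second vinyl ether to 9. The pivalate makes ring A a poor donor, and the allylsilane is a far stronger π-nucleophile than a plain alkene and attacks intramolecularly, so capture should be fast at −78 °C and the configuration at C2 should be kept. The hindered pyridine removes adventitious protic acid, which would hydrolyse the vinyl ether or protodesilylate the allylsilane.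

Step 6
Reactants: 11 4-[(2S,6R)-6-[2-(4-benzyloxy-3-methoxyphenyl)-2-hydroxyethyl]-4-methylidenetetrahydro-2H-pyran-2-yl]-2-methoxyphenyl 2,2-dimethylpropanoate
Product: 12 4-[(2S,6S)-6-[2-(4-benzyloxy-3-methoxyphenyl)-2-hydroxyethyl]-4-oxotetrahydro-2H-pyran-2-yl]-2-methoxyphenyl 2,2-dimethylpropanoate (both C8 epimers)
Conditions: OsO4 (2 mol%), NaIO4 (4 equiv), 2,6-lutidine (2 equiv), dioxane–H2O 3:1, rt
Reagents that add atoms: sodium periodate, [Na+].[O-][I](=O)(=O)=O (oxygen carried to carbon by way of OsO4)
Why: Lemieux–Johnson cleavage: catalytic dihydroxylation of the 1,1-disubstituted alkene and periodate cleavage of the diol give the ketone and formaldehyde. The buffered conditions should leave the secondary C8 carbinol, the electron-rich rings and both stereocentres untouched, which ozone would not guarantee for ring B.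

Step 7
Reactants: 12 4-[(2S,6S)-6-[2-(4-benzyloxy-3-methoxyphenyl)-2-hydroxyethyl]-4-oxotetrahydro-2H-pyran-2-yl]-2-methoxyphenyl 2,2-dimethylpropanoate
Product: 13 4-[(2S,4R,6R)-6-[2-(4-benzyloxy-3-methoxyphenyl)-2-hydroxyethyl]-4-hydroxytetrahydro-2H-pyran-2-yl]-2-methoxyphenyl 2,2-dimethylpropanoate (all-cis ring; both C8 epimers)
Conditions: NaBH4, MeOH–CH2Cl2, −40 °C
Reagents that add atoms: none
Why: Borohydride reduction of the ketone: the small hydride should attack the chair of the 2,6-cis tetrahydropyranone along the axial direction and give the equatorial (4R) alcohol, cis to the substituents on C2 and C6. The low temperature should keep the aryl pivalate from methanolysis.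

Step 8
Reactants: 13 4-[(2S,4R,6R)-6-[2-(4-benzyloxy-3-methoxyphenyl)-2-hydroxyethyl]-4-hydroxytetrahydro-2H-pyran-2-yl]-2-methoxyphenyl 2,2-dimethylpropanoate
Product: 14 4-[(2S,4R,6S)-6-[2-(4-benzyloxy-3-methoxyphenyl)ethyl]-4-hydroxytetrahydro-2H-pyran-2-yl]-2-methoxyphenyl 2,2-dimethylpropanoate
Conditions: Et3SiH (3 equiv), CF3CO2H (10 equiv), CH2Cl2, −20 to 0 °C; then aq. NaHCO3–MeOH, rt
Reagents that add atoms: none
Why: Ionic hydrogenation of a benzylic alcohol: the acid ionises only the C8 hydroxyl, whose cation is stabilised by the para-benzyloxy group of ring B, and the silane delivers hydride, so both C8 epimers converge on one compound. The C4 hydroxyl cannot ionise and the C2–O1 bond is shielded by the pivalate on ring A; the bicarbonate–methanol work-up frees the C4 hydroxyl should the acid have acylated part of it.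

Step 9
Reactants: 14 4-[(2S,4R,6S)-6-[2-(4-benzyloxy-3-methoxyphenyl)ethyl]-4-hydroxytetrahydro-2H-pyran-2-yl]-2-methoxyphenyl 2,2-dimethylpropanoate
Product: 15 (2S,4R,6S)-6-[2-(4-benzyloxy-3-methoxyphenyl)ethyl]-2-(4-hydroxy-3-methoxyphenyl)tetrahydro-2H-pyran-4-ol
Conditions: K2CO3 (0.5 equiv), MeOH, rt to 40 °C
Reagents that add atoms: none
Why: Base-catalysed transesterification of an aryl ester with methanol; the phenoxide is a good leaving group, so even the hindered pivalate should cleave under mild conditions that leave the benzyl ether and the ring alone.

Step 10
Reactants: 15 (2S,4R,6S)-6-[2-(4-benzyloxy-3-methoxyphenyl)ethyl]-2-(4-hydroxy-3-methoxyphenyl)tetrahydro-2H-pyran-4-ol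
Product: 16 (2S,4R,6S)-2-(4-hydroxy-3-methoxyphenyl)-6-[2-(4-hydroxy-3-methoxyphenyl)ethyl]tetrahydro-2H-pyran-4-ol
Conditions: H2 (1 atm), 10% Pd/C, EtOAc–MeOH, rt
Reagents that add atoms: none
Why: Hydrogenolysis of an aryl benzyl ether; under neutral conditions the O-benzyl group should be cleaved much faster than the cyclic benzylic ether C2–O1, and the reaction is stopped as soon as 15 is consumed.

## Compound list

1 | vanillin (4-hydroxy-3-methoxybenzaldehyde) | COc1cc(C=O)ccc1O | starting material
2 | 4-formyl-2-methoxyphenyl 2,2-dimethylpropanoate | COc1cc(C=O)ccc1OC(=O)C(C)(C)C | intermediate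
3 | 3-chloro-2-(trimethylsilylmethyl)prop-1-ene | C=C(CCl)C[Si](C)(C)C | starting material
4 | tributyl[2-(trimethylsilylmethyl)prop-2-en-1-yl]stannane | C=C(C[Si](C)(C)C)C[Sn](CCCC)(CCCC)CCCC | intermediate
5 | 4-[(1S)-1-hydroxy-3-(trimethylsilylmethyl)but-3-en-1-yl]-2-methoxyphenyl 2,2-dimethylpropanoate | C=C(C[Si](C)(C)C)C[C@@H](c1ccc(OC(=O)C(C)(C)C)c(OC)c1)O | intermediate
6 | ethyl vinyl ether | C=COCC | starting material
7 | 4-[(1S)-1-(ethenyloxy)-3-(trimethylsilylmethyl)but-3-en-1-yl]-2-methoxyphenyl 2,2-dimethylpropanoate | C=C(C[Si](C)(C)C)C[C@@H](c1ccc(OC(=O)C(C)(C)C)c(OC)c1)OC=C | intermediate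
8 | 4-benzyloxy-3-methoxybenzaldehyde | COc1cc(C=O)ccc1OCc1ccccc1 | starting material
9 | oxocarbenium ion from 7 and 8 (cation at C6, trifluoroborate alkoxide at C8; formed in the flask, not isolated) | C=C(C[Si](C)(C)C)C[C@@H](c1ccc(OC(=O)C(C)(C)C)c(OC)c1)[O+]=CCC(O[B-](F)(F)F)c1ccc(OCc2ccccc2)c(OC)c1 | intermediate
10 | C8 difluoroboryl ether of 11 (formed in the flask, not isolated) | COc1cc(C(OB(F)F)C[C@H]2CC(=C)C[C@@H](c3ccc(OC(=O)C(C)(C)C)c(OC)c3)O2)ccc1OCc1ccccc1 | intermediate
11 | 4-[(2S,6R)-6-[2-(4-benzyloxy-3-methoxyphenyl)-2-hydroxyethyl]-4-methylidenetetrahydro-2H-pyran-2-yl]-2-methoxyphenyl 2,2-dimethylpropanoate (2,6-cis; both C8 epimers) | COc1cc(C(O)C[C@H]2CC(=C)C[C@@H](c3ccc(OC(=O)C(C)(C)C)c(OC)c3)O2)ccc1OCc1ccccc1 | intermediate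
12 | 4-[(2S,6S)-6-[2-(4-benzyloxy-3-methoxyphenyl)-2-hydroxyethyl]-4-oxotetrahydro-2H-pyran-2-yl]-2-methoxyphenyl 2,2-dimethylpropanoate (both C8 epimers) | COc1cc(C(O)C[C@H]2CC(=O)C[C@@H](c3ccc(OC(=O)C(C)(C)C)c(OC)c3)O2)ccc1OCc1ccccc1 | intermediate
13 | 4-[(2S,4R,6R)-6-[2-(4-benzyloxy-3-methoxyphenyl)-2-hydroxyethyl]-4-hydroxytetrahydro-2H-pyran-2-yl]-2-methoxyphenyl 2,2-dimethylpropanoate (all-cis ring; both C8 epimers) | COc1cc(C(O)C[C@H]2C[C@@H](O)C[C@@H](c3ccc(OC(=O)C(C)(C)C)c(OC)c3)O2)ccc1OCc1ccccc1 | intermediate
14 | 4-[(2S,4R,6S)-6-[2-(4-benzyloxy-3-methoxyphenyl)ethyl]-4-hydroxytetrahydro-2H-pyran-2-yl]-2-methoxyphenyl 2,2-dimethylpropanoate | COc1cc(CC[C@H]2C[C@@H](O)C[C@@H](c3ccc(OC(=O)C(C)(C)C)c(OC)c3)O2)ccc1OCc1ccccc1 | intermediate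
15 | (2S,4R,6S)-6-[2-(4-benzyloxy-3-methoxyphenyl)ethyl]-2-(4-hydroxy-3-methoxyphenyl)tetrahydro-2H-pyran-4-ol | COc1cc(CC[C@H]2C[C@@H](O)C[C@@H](c3ccc(O)c(OC)c3)O2)ccc1OCc1ccccc1 | intermediate
16 | (2S,4R,6S)-2-(4-hydroxy-3-methoxyphenyl)-6-[2-(4-hydroxy-3-methoxyphenyl)ethyl]tetrahydro-2H-pyran-4-ol | COc1cc(CC[C@H]2C[C@@H](O)C[C@@H](c3ccc(O)c(OC)c3)O2)ccc1O | target

The descriptor at C6 reads R in 11 and 13 and S elsewhere only because the C8 oxygen changes the priority of the side chain; the geometry at C6 is the same from 11 to 16.

## Step count and least certain steps

Total step count: 10. Longest linear sequence: 9 steps (steps 1 and 3 to 10 from 1; steps 2 and 3 to 10 from 3 is equally long).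

**Step 5 (key step).**
- What may go wrong: the aldol addition may be slow, because aldehyde 8 is electron-rich and a weak electrophile even when complexed. The vinyl ether may then be lost by oligomerisation or acid hydrolysis before it adds.
- The boron alkoxide at C8 may ionise (ring B is a strong donor) and lead to a second addition or to elimination.
- Enantiopurity at C2 may erode by reversible benzylic ionisation or 2-oxonia-Cope rearrangement if ring closure is slower than expected.
- Fallback: it sets out from 5 and comes back at 14. The phenol of 3-(4-hydroxy-3-methoxyphenyl)propan-1-ol F1, which is bought, is benzylated (BnBr, K2CO3, acetone) to 3-(4-benzyloxy-3-methoxyphenyl)propan-1-ol F2, and this is oxidised with Dess–Martin periodinane to 3-(4-benzyloxy-3-methoxyphenyl)propanal F3. Alcohol 5 and F3 are condensed with Me3SiOTf in Et2O at −78 °C in a silyl-Prins pyran annulation, in which the oxocarbenium ion forms from the hemiacetal and is trapped by the same allylsilane. This should give the 2,6-cis 4-methylidenetetrahydropyran with the saturated chain F4. Lemieux–Johnson cleavage as in step 6 gives the tetrahydropyran-4-one F5, and NaBH4 as in step 7 gives 14. The disconnection changes to O1–C6/C5–C6, and no oxygen is ever placed on C8.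

**Step 4.**
- What may go wrong: incomplete exchange at a hindered benzylic secondary alcohol, since the reaction is an equilibrium, or attack of the electrophilic divalent palladium on the allylsilane with loss of silicon.
- Fallback: it sets out from 5 and comes back at 7 and makes no new compound. The vinyl group is taken from vinyl acetate with [Ir(cod)Cl]2 and Na2CO3 in toluene at 100 °C. The alkoxide adds to the vinyl ester and acetate leaves, so the transfer runs under basic conditions, has a carboxylate as leaving group and is not an ether–ether equilibrium. An acetal-based vinyl ether synthesis is not an option, because the oxocarbenium ion it passes through would be trapped by the allylsilane.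

**Step 8.**
- What may go wrong: the C8 cation may lose a C7 proton; the resulting styrene makes C6–O1 an allylic ether that can ionise and open the ring. Partial acylation of the C4 hydroxyl by the acid is a lesser concern.
- Fallback: it sets out from 12 and comes back at 14, replacing steps 7 and 8. The C8 hydroxyl of 12, the only hydroxyl in that compound, is converted with 1,1'-thiocarbonyldiimidazole into the C8 imidazol-1-ylcarbothioate F6. Barton–McCombie reduction with Bu3SnH and AIBN in toluene at 80 °C then gives the C8-deoxy ketone F5 already met in the fallback for step 5, and NaBH4 as in step 7 gives 14. With the alkene already cleaved, the benzylic radical has no partner for cyclisation.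

**Step 10.**
- What may go wrong: hydrogenolysis of the ring bond C2–O1, which in 15 is benzylic to a free para-hydroxyphenyl group, and with it ring opening.
- Fallback: it sets out from 14 and comes back at 16 with the last two operations reversed. Hydrogenolysis of 14 (H2, 10% Pd/C, EtOAc) gives the ring-B phenol with the ring-A pivalate still in place F7, in which the C2–O1 bond is next to the deactivated ring. Methanolysis as in step 9 under argon then gives 16.

## Further compounds

F1 | step 5 | 3-(4-hydroxy-3-methoxyphenyl)propan-1-ol (bought for the fallback) | COc1cc(CCCO)ccc1O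
F2 | step 5 | 3-(4-benzyloxy-3-methoxyphenyl)propan-1-ol | COc1cc(CCCO)ccc1OCc1ccccc1
F3 | step 5 | 3-(4-benzyloxy-3-methoxyphenyl)propanal | COc1cc(CCC=O)ccc1OCc1ccccc1
F4 | step 5 | 4-[(2S,6S)-6-[2-(4-benzyloxy-3-methoxyphenyl)ethyl]-4-methylidenetetrahydro-2H-pyran-2-yl]-2-methoxyphenyl 2,2-dimethylpropanoate | COc1cc(CC[C@H]2CC(=C)C[C@@H](c3ccc(OC(=O)C(C)(C)C)c(OC)c3)O2)ccc1OCc1ccccc1
F5 | step 5 | 4-[(2S,6S)-6-[2-(4-benzyloxy-3-methoxyphenyl)ethyl]-4-oxotetrahydro-2H-pyran-2-yl]-2-methoxyphenyl 2,2-dimethylpropanoate | COc1cc(CC[C@H]2CC(=O)C[C@@H](c3ccc(OC(=O)C(C)(C)C)c(OC)c3)O2)ccc1OCc1ccccc1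
F0 | step 4 | none | none
F6 | step 8 | 4-[(2S,6S)-6-[2-(4-benzyloxy-3-methoxyphenyl)-2-(imidazol-1-ylcarbothioyloxy)ethyl]-4-oxotetrahydro-2H-pyran-2-yl]-2-methoxyphenyl 2,2-dimethylpropanoate (both C8 epimers) | COc1cc(C(OC(=S)n2ccnc2)C[C@H]2CC(=O)C[C@@H](c3ccc(OC(=O)C(C)(C)C)c(OC)c3)O2)ccc1OCc1ccccc1
F7 | step 10 | 4-[(2S,4R,6S)-4-hydroxy-6-[2-(4-hydroxy-3-methoxyphenyl)ethyl]tetrahydro-2H-pyran-2-yl]-2-methoxyphenyl 2,2-dimethylpropanoate | COc1cc(CC[C@H]2C[C@@H](O)C[C@@H](c3ccc(OC(=O)C(C)(C)C)c(OC)c3)O2)ccc1O
A1 | alternative 1 | 2-(tert-butyldimethylsilyl)-1,3-dithiane | CC(C)(C)[Si](C)(C)C1SCCCS1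
A2 | alternative 1 | (S)-2-[2-(4-benzyloxy-3-methoxyphenyl)ethyl]oxirane | COc1cc(CC[C@H]2CO2)ccc1OCc1ccccc1
A3 | alternative 1 | (R)-2-(4-benzyloxy-3-methoxyphenyl)oxirane | COc1cc([C@@H]2CO2)ccc1OCc1ccccc1
A4 | alternative 1 | (1S)-1-(4-benzyloxy-3-methoxyphenyl)-2-[2-[(2S)-4-(4-benzyloxy-3-methoxyphenyl)-2-(tert-butyldimethylsilyloxy)butyl]-1,3-dithian-2-yl]ethanol | COc1cc(CC[C@H](O[Si](C)(C)C(C)(C)C)CC2(SCCCS2)C[C@@H](c3ccc(OCc4ccccc4)c(OC)c3)O)ccc1OCc1ccccc1
A5 | alternative 2 | (E)-5-(4-benzyloxy-3-methoxyphenyl)-3-oxopent-1-en-1-yl benzoate | COc1cc(CCC(=O)/C=C/OC(=O)c2ccccc2)ccc1OCc1ccccc1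
A6 | alternative 2 | 1-benzyloxy-4-ethenyl-2-methoxybenzene | COc1cc(C=C)ccc1OCc1ccccc1
A7 | alternative 2 | (2S,4S)-2-(4-benzyloxy-3-methoxyphenyl)-6-[2-(4-benzyloxy-3-methoxyphenyl)ethyl]-3,4-dihydro-2H-pyran-4-yl benzoate (2,4-cis) | COc1cc(CCC2=C[C@@H](OC(=O)c3ccccc3)C[C@@H](c3ccc(OCc4ccccc4)c(OC)c3)O2)ccc1OCc1ccccc1
A8 | alternative 3 | (4S)-6-(4-benzyloxy-3-methoxyphenyl)-4-[(4-benzyloxy-3-methoxyphenyl)methoxy]hex-1-en-2-yl acetate | COc1cc(CC[C@@H](CC(=C)OC(C)=O)OCc2ccc(OCc3ccccc3)c(OC)c2)ccc1OCc1ccccc1
A9 | alternative 3 | (2S,6S)-2-(4-benzyloxy-3-methoxyphenyl)-6-[2-(4-benzyloxy-3-methoxyphenyl)ethyl]tetrahydro-2H-pyran-4-one | COc1cc(CC[C@H]2CC(=O)C[C@@H](c3ccc(OCc4ccccc4)c(OC)c3)O2)ccc1OCc1ccccc1
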